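## Retrosynthetic overview

1. Labels: ring A is the 3,5-dibromo-2-aryloxyphenol ring. Ring B is the 2,4-dibromo-6-aryloxyphenol ring, numbered C1 (OH), C2 (O–ring A), C3 (H), C4 (Br), C5 (H), C6 (Br).
2. End game: the ring A OH is unmasked from OMe with BBr3, and Br at C6 of ring B is introduced ortho to the free OH. This leads back to 4-bromo-2-(2,4-dibromo-6-methoxyphenoxy)phenol.
3. Feature used: C6–C1(OH)–C2(OAr) of ring B is the CH3–CO–CH2OAr chain of an aryloxyacetone, and C3–C4(Br)–C5 is the OHC–CBr–CHO chain of bromomalonaldehyde. Ring B is therefore cut at C2–C3 and C5–C6 (three-plus-three double aldol benzannulation).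
4. The ether oxygen is attached by SN2 of the ring A phenoxide on chloroacetone, so no aryl–oxygen coupling is needed. Ring A comes from 4-bromo-2-methoxyphenol by one OH-directed bromination.
5. Ring order: ring A is bought and ring B is the only ring formed. The dialdehyde enters as its isopropyl enol ether.

Key step: step 4

Remark on the chemistry (assumption): bromomalonaldehyde is a vinylogous acid, and any base able to enolise a ketone ionises it completely; unlike the nitro analogue, its anion is assumed to be too poor an electrophile, so it enters the ring-forming step as its isopropyl enol ether (same three carbons, same oxidation level), and the C=C geometries drawn for this ether and for the open-chain intermediate are lost in ring B and do not affect the outcome.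

## Route

Step 1
Reactants: 1 4-bromo-2-methoxyphenol
Product: 2 2,4-dibromo-6-methoxyphenol
Conditions: NBS (1.0 equiv), i-Pr2NH (0.1 equiv), CH2Cl2, 0 °C → rt
Reagents that add atoms: N-bromosuccinimide (NBS), O=C1CCC(=O)N1Br
Why: Amine-catalysed NBS bromination of a phenol (electrophilic aromatic substitution through an N-bromoamine held at the OH) delivers bromine ortho to the hydroxyl, and C6 is the only free ortho or para position of 1, which steers attack away from C5, the position para to OMe.

Step 2
Reactants: 2 2,4-dibromo-6-methoxyphenol; 3 chloroacetone
Product: 4 1-(2,4-dibromo-6-methoxyphenoxy)propan-2-one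
Conditions: K2CO3 (1.5 equiv), acetone, reflux
Reagents that add atoms: none
Why: Williamson ether synthesis, in which the acidic, doubly ortho-substituted phenoxide of 2, a poor partner for any aryl coupling, should displace chloride readily by SN2 at the unhindered, carbonyl-activated primary carbon of 3.

Step 3
Reactants: 5 bromomalonaldehyde
Product: 6 (Z)-2-bromo-3-(propan-2-yloxy)prop-2-enal
Conditions: i-PrOH, p-TsOH·H2O (cat.), cyclohexane, reflux, azeotropic removal of water; used crude
Reagents that add atoms: propan-2-ol, CC(C)O
Why: Acid-catalysed O-alkylation of the enol form of a vinylogous acid (esterification-type enol ether formation), driven by removal of water, is an established way to cap halomalonaldehydes and leaves the vinylic bromide untouched.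

Step 4
Reactants: 4 1-(2,4-dibromo-6-methoxyphenoxy)propan-2-one; 6 (Z)-2-bromo-3-(propan-2-yloxy)prop-2-enal
Product: 8 4-bromo-2-(2,4-dibromo-6-methoxyphenoxy)phenol, via open-chain bromodienolate 7 (not isolated)
Conditions: KOt-Bu (3 equiv), THF/t-BuOH, −20 °C; add 6; rt → 55 °C; then 1 M HCl
Reagents that add atoms: none
Why: Proposed new method: double aldol-type condensation (three-plus-three benzannulation) in which the enolate of 4 first attacks the alkoxy-bearing carbon of 6 and expels isopropoxide, giving the delocalised dienolate 7 (shown for attack through the methyl carbon), after which bond rotation in 7, deprotonation of the second alpha carbon, attack on the remaining formyl carbon, loss of water and enolisation give the phenoxide of 8, an aromatic sink that pulls the reversible steps forward. The closest known reactions are the condensation of ketones with the sodium salt of nitromalonaldehyde to 4-nitrophenols, the annulation of ketone enolates with 2-halovinamidinium salts and the conversion of 2-methylpyrylium pseudo-bases into phenols by alkali, but a 2-bromo-3-alkoxyacrolein has not been combined with an unactivated aryloxy ketone. Ring B closes by intramolecular aldol addition in the 6-(enolendo)-exo-trig mode, the favoured mode for six-membered enolate closures, and C2–C3 and C5–C6 are the two new bonds. No stereocentre is formed, and regiochemistry needs no control because both ends of the three-carbon unit become ring CH groups, so that whichever alpha carbon reacts first Br ends para and the aryloxy group ortho to OH. The selectivity that counts is C–C bond formation against loss of bromide (substitution or O-cyclisation to a furan) and against self-aldol of 4: bromine sits on an sp2 carbon in 6 and in 7 as long as the medium stays basic, which rules out SN2 displacement, and formation of the stabilised anion 7 drains the ketone enolate irreversibly. The isopropyl cap keeps the electrophile neutral, whereas free 5 would be ionised at once to an enolate that a simple ketone enolate should not attack.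

Step 5
Reactants: 8 4-bromo-2-(2,4-dibromo-6-methoxyphenoxy)phenol
Product: 9 2,4-dibromo-6-(2,4-dibromo-6-methoxyphenoxy)phenol
Conditions: NBS (1.0 equiv), i-Pr2NH (0.1 equiv), CH2Cl2, 0 °C
Reagents that add atoms: N-bromosuccinimide (NBS), O=C1CCC(=O)N1Br
Why: Electrophilic aromatic bromination under the same OH-directed protocol should stop at 9 with one equivalent, because ring B is the only free phenol, its para position C4 is blocked and C6 is its only open ortho position, while ring A is a doubly brominated aryl ether and far less reactive.

Step 6
Reactants: 9 2,4-dibromo-6-(2,4-dibromo-6-methoxyphenoxy)phenol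
Product: 10 2,4-dibromo-6-(2,4-dibromo-6-hydroxyphenoxy)phenol (target, CNP0144684.0)
Conditions: BBr3 (3 equiv), CH2Cl2, −78 °C → rt; then H2O
Reagents that add atoms: none
Why: Lewis-acid cleavage of an aryl methyl ether, in which BBr3 binds the methoxy oxygen and bromide attacks the methyl carbon by SN2, whereas the diaryl ether offers no sp3 carbon and the aryl bromides are inert.

## Compound list

1 | 4-bromo-2-methoxyphenol | COc1cc(Br)ccc1O | starting material
2 | 2,4-dibromo-6-methoxyphenol | COc1cc(Br)cc(Br)c1O | intermediate
3 | chloroacetone (1-chloropropan-2-one) | CC(=O)CCl | starting material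
4 | 1-(2,4-dibromo-6-methoxyphenoxy)propan-2-one | CC(=O)COc1c(Br)cc(Br)cc1OC | intermediate
5 | bromomalonaldehyde (2-bromopropanedial) | O=CC(Br)C=O | starting material
6 | (Z)-2-bromo-3-(propan-2-yloxy)prop-2-enal | CC(C)O/C=C(Br)/C=O | intermediate
7 | potassium (1Z,3E)-2-bromo-6-(2,4-dibromo-6-methoxyphenoxy)-5-oxohexa-1,3-dien-1-olate | [K+].[O-]/C=C(Br)/C=C/C(=O)COc1c(Br)cc(Br)cc1OC | intermediate
8 | 4-bromo-2-(2,4-dibromo-6-methoxyphenoxy)phenol | COc1cc(Br)cc(Br)c1Oc1cc(Br)ccc1O | intermediate
9 | 2,4-dibromo-6-(2,4-dibromo-6-methoxyphenoxy)phenol | COc1cc(Br)cc(Br)c1Oc1cc(Br)cc(Br)c1O | intermediate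
10 | 2,4-dibromo-6-(2,4-dibromo-6-hydroxyphenoxy)phenol | Oc1cc(Br)cc(Br)c1Oc1cc(Br)cc(Br)c1O | target

Total step count: 6
Longest linear sequence: 5 (steps 1, 2, 4, 5, 6; step 3 is a one-step side branch)

## Steps most likely to fail

**Step 4 (bears the label "Proposed new method:").**
- What may go wrong:
  - The sequence may stall at the stabilised open-chain dienolate.
  - The ketone may self-condense faster than it is intercepted.
  - Protonation at the bromine-bearing carbon may open the way to loss of bromide by O-cyclisation.
- Fallback: it uses known chemistry, buys ring B instead of building it, sets out from 2 and comes back at 8. The phenoxide of 2 (K2CO3, DMA, 120 °C) displaces fluoride from commercial 4-bromo-2-fluorobenzaldehyde (O=Cc1ccc(Br)cc1F). This is a nucleophilic aromatic substitution ortho to the formyl group, and it should give 4-bromo-2-(2,4-dibromo-6-methoxyphenoxy)benzaldehyde F1. Baeyer–Villiger oxidation (mCPBA, CH2Cl2, rt), in which the aryloxy-substituted ring migrates, leads to 4-bromo-2-(2,4-dibromo-6-methoxyphenoxy)phenyl formate F2. Methanolysis (K2CO3, MeOH, rt) then releases 8.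

**Step 1.**
- What may go wrong: bromination para to the methoxy group (C5) may compete with attack ortho to OH (C6), and poor positional selectivity here would burden every later step.
- Fallback: it replaces electronic control by chelation control, sets out from 1 and comes back at 2. Ortho-formylation (MgCl2, Et3N, paraformaldehyde, MeCN, reflux; Casnati–Skattebøl reaction) can reach only the carbon next to OH and should give 5-bromo-2-hydroxy-3-methoxybenzaldehyde F3. Pinnick oxidation (NaClO2, NaH2PO4, 2-methylbut-2-ene, t-BuOH/H2O) gives 5-bromo-2-hydroxy-3-methoxybenzoic acid F4. Ipso-bromodecarboxylation of this salicylic acid (Br2, NaOAc, aqueous AcOH) puts bromine exactly where the carboxyl group stood and gives 2.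

**Step 5.**
- What may go wrong: attack at C5 of ring B (para to the ether oxygen) or further bromination of ring A next to OMe may erode selectivity on the most valuable intermediate.
- Fallback: it avoids any electrophilic bromination of the diaryl ether by bringing both ring B bromines in with a bought building block. It sets out from 2 and comes back at 9. The phenoxide of 2 (K2CO3, DMA, 120 °C) displaces fluoride from commercial 2,4-dibromo-6-fluorobenzaldehyde (O=Cc1c(F)cc(Br)cc1Br) to give 2,4-dibromo-6-(2,4-dibromo-6-methoxyphenoxy)benzaldehyde F5. Baeyer–Villiger oxidation (mCPBA, CH2Cl2) gives 2,4-dibromo-6-(2,4-dibromo-6-methoxyphenoxy)phenyl formate F6. Methanolysis (K2CO3, MeOH) gives 9.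

## Further compounds

F1 | step 4 | 4-bromo-2-(2,4-dibromo-6-methoxyphenoxy)benzaldehyde | COc1cc(Br)cc(Br)c1Oc1cc(Br)ccc1C=O
F2 | step 4 | 4-bromo-2-(2,4-dibromo-6-methoxyphenoxy)phenyl formate | COc1cc(Br)cc(Br)c1Oc1cc(Br)ccc1OC=O
F3 | step 1 | 5-bromo-2-hydroxy-3-methoxybenzaldehyde | COc1cc(Br)cc(C=O)c1O
F4 | step 1 | 5-bromo-2-hydroxy-3-methoxybenzoic acid | COc1cc(Br)cc(C(=O)O)c1O
F5 | step 5 | 2,4-dibromo-6-(2,4-dibromo-6-methoxyphenoxy)benzaldehyde | COc1cc(Br)cc(Br)c1Oc1cc(Br)cc(Br)c1C=O
F6 | step 5 | 2,4-dibromo-6-(2,4-dibromo-6-methoxyphenoxy)phenyl formate | COc1cc(Br)cc(Br)c1Oc1cc(Br)cc(Br)c1OC=O
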